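**Retrosynthetic overview**
1. Target 21 is traced back to hydroazulene 18 (2-acetate; free 4-, 6- and 10-hydroxyls; C8=C9 alkene): angeloylation at O6/O10, hydroxyl-directed β-epoxidation and acetate removal come last, and the 6β and 10β carbinols arise by hydride delivery from the α-oxygens on C4 and C2 across the cis ring fusion.
2. The seven-membered ring (C1, C5–C10) is closed late by metathesis at C8=C9 of 14; C10 is the carboxyl carbon of a lactone and C6 is the carbon of a nitro group (allylation at C6, later Nef reaction).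
3. The five-membered ring (C1–C5) is closed first, in the key step, by C3–C4 bond formation: intramolecular aldol of the acyclic 1,4-diketone 8, with capture of the C4 alkoxide by the ester on C1 to give the 2-oxabicyclo[2.2.1]heptanedione 10.
4. Enabling feature: C2 and C4 are 1,3-dioxygenated with only C3 between them (aldol retron), and on the cyclopentane the C4 oxygen is cis-1,3 to C10 on C1, so the tertiary aldolate can be locked as a temporary lactone bridge that makes the reversible aldol convergent at C4, marks C10 and later steers hydride to C2.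
5. Diketone 8 comes in one step from methyl 2-methylacetoacetate (C3, C2, C1, the C1 methyl, C10) and nitro enone 6 (isopropyl, C4, C5, C6) by a catalytic asymmetric Michael addition that sets C1 and C5; ring order: cyclopentane with lactone bridge, then cycloheptene, then epoxide.

Key step: step 5

Numbering: daucane numbering is used throughout (C1 ring-fusion carbon with CH3, C2 CHOH, C3 CH2, C4 C(OH)-i-Pr, C5 ring-fusion CH, C6 CHO-acyl, C7 CH2, C8 C-CH3, C9, C10 CHO-acyl); β is the face of the C1 methyl and H5, α the opposite face; "cis-daucane" means the 1β-CH3/5β-H ring fusion with 4β-isopropyl.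
Assumption: in step 4 the (S,S)-configured thiourea is taken to give the (2R,3R) adduct; should the sense of induction be the opposite, its enantiomer is used and nothing else changes.

Step 1
Reactants: 1 3-methylbutan-2-one
Product: 2 3-methyl-2-oxobutanal
Conditions: SeO2, 1,4-dioxane/H2O, reflux
Reagents that add atoms: selenium dioxide, O=[Se]=O
Why: Riley oxidation of the methyl group of a methyl ketone to the α-keto aldehyde through the enol; no stereocentre is formed.

Step 2
Reactants: 2 3-methyl-2-oxobutanal; 3 nitromethane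
Product: 4 rac-2-hydroxy-4-methyl-1-nitropentan-3-one
Conditions: Et3N (10 mol %), THF, 0 °C
Reagents that add atoms: none
Why: Henry (nitroaldol) reaction in which the nitronate adds chemoselectively to the aldehyde carbonyl of the keto aldehyde; the racemic carbinol centre is destroyed in step 3.

Step 3
Reactants: 4 rac-2-hydroxy-4-methyl-1-nitropentan-3-one
Product: 6 (E)-4-methyl-1-nitropent-1-en-3-one, via mesylate 5 (not isolated)
Conditions: MsCl, Et3N, CH2Cl2, −40 → 0 °C
Reagents that add atoms: none
Why: mesylation followed by E1cB elimination through the nitronate should give the conjugated nitroalkene as the thermodynamically preferred (E)-isomer.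

Step 4
Reactants: 6 (E)-4-methyl-1-nitropent-1-en-3-one; 7 methyl 2-methyl-3-oxobutanoate
Product: 8 methyl (2R,3R)-2-acetyl-2-methyl-3-(2-methylpropanoyl)-4-nitrobutanoate
Conditions: 1-[3,5-bis(trifluoromethyl)phenyl]-3-[(1S,2S)-2-(dimethylamino)cyclohexyl]thiourea (10 mol %), toluene, −40 °C
Reagents that add atoms: none
Why: organocatalytic Michael addition of an α-substituted β-keto ester to a nitroalkene, in which the thiourea binds the nitro group (the stronger acceptor, so attack occurs at the carbon bearing the isobutyryl group) while the tertiary amine delivers the enolate, setting the quaternary C1 and the tertiary C5 centre in one catalyst-organized transition state.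

Step 5
Reactants: 8 methyl (2R,3R)-2-acetyl-2-methyl-3-(2-methylpropanoyl)-4-nitrobutanoate
Product: 10 (1S,4R,7R)-4-methyl-7-(nitromethyl)-1-(propan-2-yl)-2-oxabicyclo[2.2.1]heptane-3,5-dione, via lithium aldolate 9 (not isolated)
Conditions: LiN(i-Pr)2 (2.1 equiv), THF, −78 → −30 °C; then AcOH, −78 °C
Reagents that add atoms: none
Why: The first equivalent of base converts the nitro group into its nitronate (which also blocks loss of nitrite), and the second forms the kinetic enolate of the acetyl group, which adds to the isobutyryl carbonyl in the classical base-mediated cyclization of a 1,4-diketone (intramolecular ketone–ketone aldol). The carbocycle closes in the 5-(enolendo)-exo-trig mode by C3–C4 bond formation and the lactone bridge closes by a 5-exo-trig acyl substitution of the C4 alkoxide on the methyl ester at C1; the closest known reaction type is the tandem aldol–lactonization used to trap tertiary aldolates. C4 is the only new stereocentre: the aldol is reversible at this temperature, whereas only the aldolate whose oxygen is cis to the ester (isopropyl anti to the nitromethyl group on C5) can lactonize, so irreversible lactone formation should drain the equilibrium into the (4S) series. The step needs site selectivity in enolization (acetyl methyl over the hindered methines at C5 and in the isopropyl group), which the kinetic amide base at −78 °C secures, and it needs the β-acyloxy ketone of the product to survive, which is why exactly two equivalents of base are used and the mixture is quenched cold with acetic acid. C1 and C5 are carried over unchanged from 8, because C1 is quaternary and C5 lies next to the nitronate carbon, which disfavours its deprotonation.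

Step 6
Reactants: 10 (1S,4R,7R)-4-methyl-7-(nitromethyl)-1-(propan-2-yl)-2-oxabicyclo[2.2.1]heptane-3,5-dione
Product: 11 (1S,4R,5S,7R)-5-hydroxy-4-methyl-7-(nitromethyl)-1-(propan-2-yl)-2-oxabicyclo[2.2.1]heptan-3-one
Conditions: LiBH(s-Bu)3 (2.2 equiv), THF, −78 °C; aq. NH4Cl
Reagents that add atoms: none
Why: hydride reduction of a norbornanone-type ketone, in which the bulky borohydride attacks the exo face (syn to the one-carbon bridge C5, which shows only H on that side) and not the endo face under the lactone bridge, giving the endo (2α) alcohol.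

Step 7
Reactants: 11 (1S,4R,5S,7R)-5-hydroxy-4-methyl-7-(nitromethyl)-1-(propan-2-yl)-2-oxabicyclo[2.2.1]heptan-3-one
Product: 12 (1S,4R,5S,7R)-5-hydroxy-4-methyl-7-(3-methyl-1-nitrobut-3-en-1-yl)-1-(propan-2-yl)-2-oxabicyclo[2.2.1]heptan-3-one
Conditions: Pd(PPh3)4 (5 mol %), 2-methylallyl acetate (1.05 equiv), DBU, THF, 40 °C
Reagents that add atoms: 2-methylallyl acetate, CC(=C)COC(C)=O
Why: Tsuji–Trost allylation in which zerovalent palladium ionizes the allylic acetate and the DBU-generated nitronate is C-allylated by the symmetrical π-allyl complex; the new centre at the nitro carbon is of no consequence because it becomes the C6 carbonyl.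

Step 8
Reactants: 12 (1S,4R,5S,7R)-5-hydroxy-4-methyl-7-(3-methyl-1-nitrobut-3-en-1-yl)-1-(propan-2-yl)-2-oxabicyclo[2.2.1]heptan-3-one
Product: 13 (1R,2S,4S,5R)-2,4-dihydroxy-N-methoxy-N,1-dimethyl-5-(3-methyl-1-nitrobut-3-en-1-yl)-4-(propan-2-yl)cyclopentane-1-carboxamide
Conditions: MeNHOMe·HCl, AlMe3, CH2Cl2, 0 °C → rt
Reagents that add atoms: N,O-dimethylhydroxylamine hydrochloride, Cl.CNOC
Why: Weinreb aminolysis in which the dimethylaluminium amide opens the strained bridged lactone, turning C10 into an acyl group set up for single addition and releasing the tertiary 4-hydroxyl.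

Step 9
Reactants: 13 (1R,2S,4S,5R)-2,4-dihydroxy-N-methoxy-N,1-dimethyl-5-(3-methyl-1-nitrobut-3-en-1-yl)-4-(propan-2-yl)cyclopentane-1-carboxamide
Product: 14 1-[(1R,2S,4S,5R)-2,4-dihydroxy-1-methyl-5-(3-methyl-1-nitrobut-3-en-1-yl)-4-(propan-2-yl)cyclopentyl]prop-2-en-1-one
Conditions: LiN(SiMe3)2 (3.1 equiv), THF, −78 °C; CH2=CHMgBr (2.5 equiv), −78 → 0 °C; inverse quench into cold aq. AcOH
Reagents that add atoms: vinylmagnesium bromide, C=C[Mg]Br
Why: Weinreb ketone synthesis in which the nitro group and both hydroxyls are first masked as lithium salts and the chelated tetrahedral adduct keeps the vinyl ketone latent until the acidic quench, which should prevent over-addition and nitronate–enone cyclization.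

Step 10
Reactants: 14 1-[(1R,2S,4S,5R)-2,4-dihydroxy-1-methyl-5-(3-methyl-1-nitrobut-3-en-1-yl)-4-(propan-2-yl)cyclopentyl]prop-2-en-1-one
Product: 15 2α,4α-dihydroxy-6-nitro-cis-dauc-8-en-10-one
Conditions: second-generation Hoveyda–Grubbs catalyst RuCl2(=CH-C6H4-2-O-i-Pr)(H2IMes) (5 mol %), CH2Cl2, 40 °C, 2 mM
Reagents that add atoms: none
Why: ring-closing olefin metathesis, in which the two alkenes sit on cis substituents of the cyclopentane so that loss of ethylene closes the seven-membered ring at C8=C9 as a trisubstituted enone.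

Step 11
Reactants: 15 2α,4α-dihydroxy-6-nitro-cis-dauc-8-en-10-one
Product: 16 2α-acetoxy-4α,10β-dihydroxy-6-nitro-cis-dauc-8-ene
Conditions: SmI2 (30 mol %), CH3CHO (8 equiv), THF, −10 °C
Reagents that add atoms: acetaldehyde, CC=O
Why: Evans–Tishchenko reduction, in which the hemiacetal formed from the 2α-hydroxyl and acetaldehyde on trivalent samarium transfers hydride through a six-membered transition state to the α face of the C10 carbonyl, giving the 1,3-anti (10β) alcohol and leaving the directing hydroxyl as its acetate, which distinguishes O2 from O10.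

Step 12
Reactants: 16 2α-acetoxy-4α,10β-dihydroxy-6-nitro-cis-dauc-8-ene
Product: 17 2α-acetoxy-4α,10β-dihydroxy-cis-dauc-8-en-6-one
Conditions: DBU (1.1 equiv), MeCN, 0 °C; then aq. TiCl3, NH4OAc, rt
Reagents that add atoms: water, O
Why: Nef reaction in its reductive form, in which trivalent titanium reduces the nitronate to the imine that is hydrolysed in the buffered medium to the C6 ketone without strong acid or base.

Step 13
Reactants: 17 2α-acetoxy-4α,10β-dihydroxy-cis-dauc-8-en-6-one
Product: 18 2α-acetoxy-cis-dauc-8-ene-4α,6β,10β-triol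
Conditions: Me4NBH(OAc)3, MeCN/AcOH (1:1), −20 °C
Reagents that add atoms: none
Why: Evans–Saksena hydroxyl-directed reduction, in which the acetoxyborohydride exchanged onto the 4α-hydroxyl delivers hydride intramolecularly to the α face of the C6 carbonyl, whose orientation is fixed by the seven-membered ring, giving the 6β (1,3-anti) alcohol.

Step 14
Reactants: 18 2α-acetoxy-cis-dauc-8-ene-4α,6β,10β-triol
Product: 19 2α-acetoxy-8β,9β-epoxy-cis-daucane-4α,6β,10β-triol
Conditions: VO(acac)2 (5 mol %), t-BuOOH, CH2Cl2, 0 °C → rt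
Reagents that add atoms: tert-butyl hydroperoxide, CC(C)(C)OO
Why: vanadium-catalysed hydroxyl-directed epoxidation, in which the allylic 10β- and homoallylic 6β-hydroxyls bind the vanadium peroxide and deliver oxygen to the β face of the C8=C9 bond.

Step 15
Reactants: 19 2α-acetoxy-8β,9β-epoxy-cis-daucane-4α,6β,10β-triol
Product: 20 2α-acetoxy-6β,10β-bis(angeloyloxy)-8β,9β-epoxy-cis-daucan-4α-ol
Conditions: angelic acid (6 equiv), 2,4,6-Cl3C6H2COCl, Et3N, toluene, rt; then 19, 75 °C
Reagents that add atoms: angelic acid, C/C=C(/C)C(=O)O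
Why: Yamaguchi-type esterification through the mixed anhydride, a protocol that acylates hindered secondary alcohols without isomerizing the (Z)-2-methylbut-2-enoyl group, while the tertiary 4-hydroxyl does not react.

Step 16
Reactants: 20 2α-acetoxy-6β,10β-bis(angeloyloxy)-8β,9β-epoxy-cis-daucan-4α-ol
Product: 21 6β,10β-bis(angeloyloxy)-8β,9β-epoxy-cis-daucane-2α,4α-diol
Conditions: K2CO3 (0.3 equiv), MeOH, 0 °C
Reagents that add atoms: none
Why: base-catalysed transesterification, in which the unconjugated acetate (assisted by the cis 4-hydroxyl) should be methanolysed much faster than the conjugated, α-branched angelates, with the epoxide untouched.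

**Compound list**
1 | 3-methylbutan-2-one | CC(=O)C(C)C | starting material
2 | 3-methyl-2-oxobutanal | CC(C)C(=O)C=O | intermediate
3 | nitromethane | C[N+](=O)[O-] | starting material
4 | rac-2-hydroxy-4-methyl-1-nitropentan-3-one | CC(C)C(=O)C(O)C[N+](=O)[O-] | intermediate
5 | 4-methyl-1-nitro-3-oxopentan-2-yl methanesulfonate (mesylate, not isolated) | CC(C)C(=O)C(OS(C)(=O)=O)C[N+](=O)[O-] | intermediate
6 | (E)-4-methyl-1-nitropent-1-en-3-one | CC(C)C(=O)/C=C/[N+](=O)[O-] | intermediate
7 | methyl 2-methyl-3-oxobutanoate | COC(=O)C(C)C(C)=O | starting material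
8 | methyl (2R,3R)-2-acetyl-2-methyl-3-(2-methylpropanoyl)-4-nitrobutanoate | COC(=O)[C@@](C)(C(C)=O)[C@H](C[N+](=O)[O-])C(=O)C(C)C | intermediate
9 | methyl (1R,2R,3S)-3-hydroxy-1-methyl-2-(nitromethyl)-5-oxo-3-(propan-2-yl)cyclopentane-1-carboxylate (present as the lithium aldolate, drawn as the neutral hydroxy ester; not isolated) | COC(=O)[C@@]1(C)C(=O)C[C@](O)(C(C)C)[C@H]1C[N+](=O)[O-] | intermediate
10 | (1S,4R,7R)-4-methyl-7-(nitromethyl)-1-(propan-2-yl)-2-oxabicyclo[2.2.1]heptane-3,5-dione (nitromethyl syn to the lactone bridge) | O=C1O[C@]2(C(C)C)CC(=O)[C@@]1(C)[C@@H]2C[N+](=O)[O-] | intermediate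
11 | (1S,4R,5S,7R)-5-hydroxy-4-methyl-7-(nitromethyl)-1-(propan-2-yl)-2-oxabicyclo[2.2.1]heptan-3-one (endo alcohol) | O=C1O[C@]2(C(C)C)C[C@H](O)[C@@]1(C)[C@@H]2C[N+](=O)[O-] | intermediate
12 | (1S,4R,5S,7R)-5-hydroxy-4-methyl-7-(3-methyl-1-nitrobut-3-en-1-yl)-1-(propan-2-yl)-2-oxabicyclo[2.2.1]heptan-3-one (both epimers at the nitro carbon) | O=C1O[C@]2(C(C)C)C[C@H](O)[C@@]1(C)[C@@H]2C(CC(C)=C)[N+](=O)[O-] | intermediate
13 | (1R,2S,4S,5R)-2,4-dihydroxy-N-methoxy-N,1-dimethyl-5-(3-methyl-1-nitrobut-3-en-1-yl)-4-(propan-2-yl)cyclopentane-1-carboxamide (both epimers at the nitro carbon) | CON(C)C(=O)[C@@]1(C)[C@@H](O)C[C@](O)(C(C)C)[C@H]1C(CC(C)=C)[N+](=O)[O-] | intermediate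
14 | 1-[(1R,2S,4S,5R)-2,4-dihydroxy-1-methyl-5-(3-methyl-1-nitrobut-3-en-1-yl)-4-(propan-2-yl)cyclopentyl]prop-2-en-1-one (both epimers at the nitro carbon) | C=CC(=O)[C@@]1(C)[C@@H](O)C[C@](O)(C(C)C)[C@H]1C(CC(C)=C)[N+](=O)[O-] | intermediate
15 | 2α,4α-dihydroxy-6-nitro-cis-dauc-8-en-10-one (both C6 epimers) | [O-][N+](=O)C1CC(C)=CC(=O)[C@@]2(C)[C@@H](O)C[C@](O)(C(C)C)[C@@H]12 | intermediate
16 | 2α-acetoxy-4α,10β-dihydroxy-6-nitro-cis-dauc-8-ene (both C6 epimers) | [O-][N+](=O)C1CC(C)=C[C@H](O)[C@@]2(C)[C@@H](OC(C)=O)C[C@](O)(C(C)C)[C@@H]12 | intermediate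
17 | 2α-acetoxy-4α,10β-dihydroxy-cis-dauc-8-en-6-one | O=C1CC(C)=C[C@H](O)[C@@]2(C)[C@@H](OC(C)=O)C[C@](O)(C(C)C)[C@@H]12 | intermediate
18 | 2α-acetoxy-cis-dauc-8-ene-4α,6β,10β-triol | O[C@@H]1CC(C)=C[C@H](O)[C@@]2(C)[C@@H](OC(C)=O)C[C@](O)(C(C)C)[C@@H]12 | intermediate
19 | 2α-acetoxy-8β,9β-epoxy-cis-daucane-4α,6β,10β-triol | O[C@@H]1C[C@]2(C)O[C@@H]2[C@H](O)[C@@]2(C)[C@@H](OC(C)=O)C[C@](O)(C(C)C)[C@@H]12 | intermediate
20 | 2α-acetoxy-6β,10β-bis(angeloyloxy)-8β,9β-epoxy-cis-daucan-4α-ol | C/C=C(/C)C(=O)O[C@@H]1C[C@]2(C)O[C@@H]2[C@H](OC(=O)/C(C)=C\C)[C@@]2(C)[C@@H](OC(C)=O)C[C@](O)(C(C)C)[C@@H]12 | intermediate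
21 | 6β,10β-bis(angeloyloxy)-8β,9β-epoxy-cis-daucane-2α,4α-diol (CNP0265715.2) | C/C=C(/C)C(=O)O[C@@H]1C[C@]2(C)O[C@@H]2[C@H](OC(=O)/C(C)=C\C)[C@@]2(C)[C@@H](O)C[C@](O)(C(C)C)[C@@H]12 | target

**Step count and risks**
Total steps: 16. Longest linear sequence: 16 steps (1 → 21); 3 and 7 enter as purchased building blocks.

Steps most likely to fail:

Step 5 (key step). What may go wrong: base-induced β-elimination of the lactone carboxylate from the β-acyloxy ketone once the bridge has formed (opening to a cyclopentenone acid), or enolate equilibration to the isobutyryl side before ring closure. Fallback, using Lewis-acid instead of enolate chemistry: 8 is silylated (Me3SiOTf, Et3N, CH2Cl2, 0 °C) to the bis-silyl derivative F1 (silyl enol ether of the acetyl group plus silyl nitronate). TiCl4 (CH2Cl2, −78 °C) should then effect the intramolecular Mukaiyama aldol addition to the isobutyryl carbonyl. Aqueous work-up restores the nitro group and gives hydroxy ester 9, which is isolated this time. It is lactonized with camphorsulfonic acid in toluene at 60 °C (only the cis hydroxy ester can close), rejoining the route at 10.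

Step 4. What may go wrong: poor discrimination between acetyl and ester groups at the forming quaternary centre (low diastereoselectivity at C1), and loss of nitrous acid from the β-nitro ketone under amine catalysis.

Step 9. What may go wrong: addition of the organomagnesium reagent to the nitronate, and conjugate addition of the nitronate to the freshly released vinyl ketone during work-up. Fallback, an aldehyde/organozinc route in which no enone coexists with a nitronate: from 13, i-Bu2AlH (THF, −78 °C) should give the aldehyde F2. Divinylzinc, Zn(CH=CH2)2, which tolerates nitroalkanes, adds to give the allylic alcohol F3 (both C10 epimers). Ring-closing metathesis under the conditions of step 10 gives the cycloheptenol F4, and MnO2 (CH2Cl2, rt) oxidizes only the allylic alcohol, rejoining the route at 15.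

**Further compounds**
F1 | step 5 | methyl (2R,3R)-2-methyl-3-(2-methylpropanoyl)-2-[1-(trimethylsilyloxy)ethenyl]-4-[(trimethylsilyloxy)(oxido)-λ5-azanylidene]butanoate (bis-silyl derivative of 8) | COC(=O)[C@@](C)(C(=C)O[Si](C)(C)C)[C@H](C=[N+]([O-])O[Si](C)(C)C)C(=O)C(C)C
F2 | step 9 | (1R,2S,4S,5R)-2,4-dihydroxy-1-methyl-5-(3-methyl-1-nitrobut-3-en-1-yl)-4-(propan-2-yl)cyclopentane-1-carbaldehyde | O=C[C@@]1(C)[C@@H](O)C[C@](O)(C(C)C)[C@H]1C(CC(C)=C)[N+](=O)[O-]
F3 | step 9 | 1-[(1R,2S,4S,5R)-2,4-dihydroxy-1-methyl-5-(3-methyl-1-nitrobut-3-en-1-yl)-4-(propan-2-yl)cyclopentyl]prop-2-en-1-ol (both carbinol epimers) | C=CC(O)[C@@]1(C)[C@@H](O)C[C@](O)(C(C)C)[C@H]1C(CC(C)=C)[N+](=O)[O-]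
F4 | step 9 | 6-nitro-cis-dauc-8-ene-2α,4α,10-triol (both C6 and C10 epimers) | [O-][N+](=O)C1CC(C)=CC(O)[C@@]2(C)[C@@H](O)C[C@](O)(C(C)C)[C@@H]12
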